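**Retrosynthetic overview**

1. The esters go on last: the angelate on a 2α-alcohol (from a C2 ketone, hydride on the β-face) and the 3,4,5-trimethoxybenzoate on C6 by Mitsunobu inversion of a 6α-alcohol. The C4 carbinol comes from a C4 ketone plus an isopropyl nucleophile, and the C8 methyl with the C8=C9 alkene from the enol triflate of a C8 ketone.
2. The plan rests on the cis-fused bicyclo[5.3.0]decane in which the quaternary C1 (CH3) is bonded to the fusion CH C5 and the oxygenated C6 is the next atom of the seven-membered ring. This is what a 1,2-shift of the C1–C6 fusion bond to C5 leaves behind in an angular-methyl trans-decalin-5,6-diol 5-mesylate (C1–C5 made, C1–C6 broken, C6 becomes C=O).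
3. Ring order: cyclohexanes A (C1–C6) and B (C1,C6–C10) come with (R)-Wieland–Miescher ketone; step 7 turns them in one event into the cyclopentane (C1–C5) and the cycloheptanone (C1,C5–C10).
4. The mesylate is reached through the Δ5 bis-ketal, allylic oxidation at C4 (a placeholder oxygen for the later carbinol), α-face dihydroxylation of C5=C6 and mesylation of the secondary C5 hydroxyl.
5. After the shift the C6 ketone is used once more: the β-placed C8 ketal opens by E1cB, which distinguishes C8 from C2; C8, C4, C6 and C2 are then finished in that order.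

Key step: step 7

Remark 1: locants are those of the target and are kept for the decalins; β is the face of the C1 methyl, so the target SMILES reads 1β-CH3, 5β-H (cis fusion), 4α-OH/4β-isopropyl, 6β-aroyloxy, 2α-(Z)-2-methylbut-2-enoyloxy.
Remark 2: O=C1CCCC2=CC(=O)CC[C@@]12C is the (R)-(−)-enantiomer of Wieland–Miescher ketone and is taken as commercial.
Remark 3: the C4 configuration of 5–22 and the 6α configuration of 13–27 are the expected ones; C4 is erased in step 15 and C6 is inverted in step 18.

**Route**

Step 1
Reactants: 1 (R)-Wieland–Miescher ketone; 2 ethylene glycol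
Product: 3 1β-methyl-Δ5(6)-octalin-2,8-dione bis(ethylene ketal)
Conditions: HOCH2CH2OH (excess), p-TsOH (cat.), benzene, reflux, Dean–Stark
Reagents that add atoms: ethylene glycol (2), OCCO
Why: Acid-catalysed ketalisation of both carbonyls with azeotropic water removal; the enone ketalises through its dienol ether so the alkene settles out of conjugation at C5=C6, as in Δ5-3-ketals of 4-en-3-ones, and the quaternary C1 is untouched.

Step 2
Reactants: 3 Δ5 bis-ketal
Product: 4 1β-methyl-Δ5(6)-octalin-2,4,8-trione 2,8-bis(ethylene ketal) (enone C4=O/C5=C6)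
Conditions: Rh2(cap)4 (1 mol %), t-BuOOH (70% aq.), 1,2-dichloroethane, 40 °C
Reagents that add atoms: tert-butyl hydroperoxide, CC(C)(C)OO
Why: Radical allylic oxidation (tert-butylperoxyl chain, dirhodium caprolactamate catalysis) should go to the C4 methylene, because C7 is deactivated by the adjacent ketal carbon C8, the pattern of C7 oxidation in Δ5-steroid 3-ketals; no base is present, so the β-keto ketal formed is not opened.

Step 3
Reactants: 4 enone
Product: 5 4β-hydroxy-1β-methyl-Δ5(6)-octalin-2,8-dione bis(ethylene ketal)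
Conditions: NaBH4, CeCl3·7H2O, MeOH, −20 °C
Reagents that add atoms: none
Why: Luche 1,2-reduction; axial hydride delivery on the α-face should give the equatorial 4β-alcohol (the sense found for Δ5-7-ketones), a placeholder centre that is oxidised again in step 15.

Step 4
Reactants: 5 allylic alcohol; 6 4-methoxybenzyl chloride
Product: 7 4β-(4-methoxybenzyloxy)-1β-methyl-Δ5(6)-octalin-2,8-dione bis(ethylene ketal)
Conditions: NaH, Bu4NI (cat.), THF/DMF, 0 °C → rt
Reagents that add atoms: 4-methoxybenzyl chloride (6), COc1ccc(CCl)cc1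
Why: Williamson etherification of the secondary alkoxide; the PMB ether tolerates osmium, amide bases, hydride and Grignard reagents and is later removed oxidatively.

Step 5
Reactants: 7 PMB ether
Product: 8 5α,6α-dihydroxy-4β-(4-methoxybenzyloxy)-1β-methyl-trans-decalin-2,8-dione bis(ethylene ketal)
Conditions: OsO4 (5 mol %), NMO, acetone/H2O, rt
Reagents that add atoms: osmium tetroxide, O=[Os](=O)(=O)=O; N-methylmorpholine N-oxide, C[N+]1([O-])CCOCC1
Why: Upjohn dihydroxylation; OsO4 adds syn on the α-face, anti to the axial C1 methyl and to the 4β-ether, which sets C5 (equatorial secondary OH) and C6 (axial tertiary OH) and makes the ring fusion trans.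

Step 6
Reactants: 8 diol; 9 methanesulfonyl chloride
Product: 10 6α-hydroxy-5α-mesyloxy-4β-(4-methoxybenzyloxy)-1β-methyl-trans-decalin-2,8-dione bis(ethylene ketal)
Conditions: MsCl, Et3N, CH2Cl2, 0 °C
Reagents that add atoms: methanesulfonyl chloride (9), CS(Cl)(=O)=O
Why: Sulfonylation through sulfene is selective for the secondary equatorial C5 hydroxyl; the axial tertiary C6 hydroxyl does not react at 0 °C.

Step 7
Reactants: 10 diol monomesylate
Product: 11 cis-fused 4β-(4-methoxybenzyloxy)-1β-methyl-5β-H-hydroazulene-2,6,8-trione 2,8-bis(ethylene ketal)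
Conditions: KHMDS (1.0 equiv), THF, −78 → 0 °C; pH 7 buffer
Reagents that add atoms: none
Why: KHMDS converts the axial tertiary C6 hydroxyl into its potassium alkoxide, whose lone pair pushes the C6–C1 ring-fusion bond, held antiperiplanar to the equatorial C5–OMs bond by the trans-decalin chair, onto C5 as mesylate leaves, in a concerted semipinacol 1,2-shift that leaves the C6 ketone. This is the pinacol-type rearrangement of decalin-1,2-diol monosulfonates to hydroazulenones. The cyclopentane (C1–C5) closes through the new C1–C5 bond as a ring contraction by 1,2-alkyl shift, and because the migrating bond is the ring fusion, the cycloheptanone (C1, C5–C10) arises in the same event by ring expansion. C5 is the only new stereocentre: it is inverted by backside displacement while the migrating C1 keeps its configuration, so H-5 should come out cis to the C1 methyl. The step needs C1 to migrate rather than C3 or C7 and no epoxide to form: only ring bonds are anti to the equatorial leaving group, the cis 5,6-oxygens cannot close an epoxide, and the equally aligned C4–C3 bond has no alkoxide behind it because O4 is an ether. One equivalent of base at low temperature keeps the β-keto ketal product from being enolised before the quench.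

Step 8
Reactants: 11 hydroazulen-6-one
Product: 12 8-(2-hydroxyethoxy)-4β-(4-methoxybenzyloxy)-1β-methyl-5β-H-hydroazul-7-ene-2,6-dione 2-(ethylene ketal)
Conditions: KHMDS (1.1 equiv), THF, −78 → 0 °C; aq. NH4Cl
Reagents that add atoms: none
Why: Kinetic deprotonation at the C7 methylene (not the hindered C5 methine) gives an enolate that expels the aligned C8 ketal oxygen by E1cB β-elimination (retro-oxa-Michael); only the ketal β to the ketone can open, so C8 is unmasked as a vinylogous ester while the C2 ketal and C5 stay as they are.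

Step 9
Reactants: 12 vinylogous ester
Product: 13 6α-hydroxy-8-(2-hydroxyethoxy)-4β-(4-methoxybenzyloxy)-1β-methyl-5β-H-hydroazul-7-en-2-one ethylene ketal
Conditions: DIBAL-H, CH2Cl2, −78 °C; Rochelle salt
Reagents that add atoms: none
Why: 1,2-Reduction of the vinylogous ester carbonyl (first half of a Stork–Danheiser sequence) under steric approach control: the bulky hydride should add on the face flanked by H-5, opposite the quaternary C1, to give the 6α-alcohol (oxygen trans to H-5).

Step 10
Reactants: 13 diol; 14 tert-butyldimethylsilyl chloride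
Product: 15 bis-TBS ether of 13 (6α-OTBS; 8-OCH2CH2OTBS)
Conditions: TBSCl, imidazole, DMAP (cat.), DMF, rt
Reagents that add atoms: tert-butyldimethylsilyl chloride (14), CC(C)(C)[Si](C)(C)Cl
Why: Silylation of the allylic secondary and the primary hydroxyl under basic conditions that leave the acid-labile 3-alkoxyallyl alcohol intact.

Step 11
Reactants: 15 bis-silyl ether
Product: 16 6α-(tert-butyldimethylsilyloxy)-4β-(4-methoxybenzyloxy)-1β-methyl-5β-H-hydroazulene-2,8-dione 2-(ethylene ketal)
Conditions: 0.1 M HCl, THF/H2O, 0 °C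
Reagents that add atoms: water, O
Why: Enol ether hydrolysis (C7 protonation, water addition to the C8 oxocarbenium ion, loss of the silylated glycol) is far faster than hydrolysis of the hindered C2 dioxolane, so only the C8 ketone is released; the silyl ether at C6 disfavours ionisation towards an enone.

Step 12
Reactants: 16 C8 ketone; 17 N-phenylbis(trifluoromethanesulfonimide)
Product: 19 8-triflyloxy-Δ8(9) enol triflate of 16 (6α-OTBS; 4β-OPMB; C2 ketal), via potassium enolate 18 (not isolated)
Conditions: KHMDS, THF, −78 °C; then PhNTf2, −78 → −20 °C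
Reagents that add atoms: N-phenylbis(trifluoromethanesulfonimide) (17), O=S(=O)(N(c1ccccc1)S(=O)(=O)C(F)(F)F)C(F)(F)F
Why: Kinetic enolisation of a β-silyloxy ketone with a bulky amide base should occur at C9, away from the oxygen-bearing and more hindered C7 side, and O-triflation fixes the C8=C9 position; −78 °C avoids β-elimination of the silyloxy group.

Step 13
Reactants: 19 enol triflate; 20 methylmagnesium bromide
Product: 21 6α-(tert-butyldimethylsilyloxy)-4β-(4-methoxybenzyloxy)-1β,8-dimethyl-5β-H-hydroazul-8-en-2-one ethylene ketal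
Conditions: MeMgBr, Fe(acac)3 (5 mol %), THF/NMP, −20 °C
Reagents that add atoms: methylmagnesium bromide (20), C[Mg]Br
Why: Iron-catalysed Kumada-type coupling of an alkenyl triflate (Kochi–Fürstner) replaces OTf by CH3 without moving the double bond; ketal, silyl ether and PMB ether are inert.

Step 14
Reactants: 21 PMB ether
Product: 22 4β-hydroxy-6α-(tert-butyldimethylsilyloxy)-1β,8-dimethyl-5β-H-hydroazul-8-en-2-one ethylene ketal
Conditions: DDQ, CH2Cl2/pH 7 buffer, 0 °C
Reagents that add atoms: none
Why: Oxidative PMB cleavage (benzylic hydride abstraction by DDQ, hydrolysis of the oxocarbenium ion); silyl ether, ketal and the trisubstituted alkene are untouched in buffered medium.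

Step 15
Reactants: 22 C4 alcohol
Product: 23 6α-(tert-butyldimethylsilyloxy)-1β,8-dimethyl-5β-H-hydroazul-8-ene-2,4-dione 2-(ethylene ketal)
Conditions: Dess–Martin periodinane, NaHCO3, CH2Cl2, 0 °C → rt
Reagents that add atoms: none
Why: Dess–Martin oxidation under buffered, non-basic conditions gives the C4 ketone without epimerising C5 or eliminating the β-silyloxy group or the β-ketal oxygen.

Step 16
Reactants: 23 C4 ketone; 24 isopropylmagnesium chloride
Product: 26 4α-hydroxy-4β-isopropyl-6α-(tert-butyldimethylsilyloxy)-1β,8-dimethyl-5β-H-hydroazul-8-en-2-one ethylene ketal, via isopropylcerium dichloride 25 (not isolated)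
Conditions: i-PrMgCl, CeCl3, THF, −78 °C; then 23, −78 → −40 °C; aq. NH4Cl
Reagents that add atoms: isopropylmagnesium chloride (24), CC(C)[Mg]Cl
Why: Organocerium (Imamoto) 1,2-addition suppresses enolisation and β-hydride reduction; the nucleophile should enter the cyclopentanone on the convex β-face, anti to the C5–C6 bond and to the 6α-silyloxy group under the ring, giving 4β-isopropyl and 4α-hydroxyl.

Step 17
Reactants: 26 silyl ether
Product: 27 4α,6α-dihydroxy-4β-isopropyl-1β,8-dimethyl-5β-H-hydroazul-8-en-2-one ethylene ketal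
Conditions: TBAF, THF, rt
Reagents that add atoms: none
Why: Fluoride-induced desilylation of the secondary silyl ether; ketal, alkene and the tertiary alcohol are inert.

Step 18
Reactants: 27 6α-alcohol; 28 3,4,5-trimethoxybenzoic acid
Product: 29 4α-hydroxy-4β-isopropyl-1β,8-dimethyl-6β-(3,4,5-trimethoxybenzoyloxy)-5β-H-hydroazul-8-en-2-one ethylene ketal
Conditions: PPh3, DIAD, toluene, 0 °C → rt
Reagents that add atoms: 3,4,5-trimethoxybenzoic acid (28), COc1cc(C(=O)O)cc(OC)c1OC
Why: Mitsunobu esterification: the secondary 6α-alcohol is activated as its oxyphosphonium ion and displaced by the carboxylate in an SN2 reaction from the open face next to H-5, which should install the ester with inversion (6β, cis to H-5); the tertiary C4 alcohol is not activated.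

Step 19
Reactants: 29 C2 ketal
Product: 30 4α-hydroxy-4β-isopropyl-1β,8-dimethyl-6β-(3,4,5-trimethoxybenzoyloxy)-5β-H-hydroazul-8-en-2-one
Conditions: PPTS, acetone/H2O, 40 °C
Reagents that add atoms: water, O
Why: Mild acid-catalysed ketal hydrolysis; ester and alkene tolerate PPTS, and the mild acid and low temperature should keep the tertiary β-hydroxy ketone from dehydrating.

Step 20
Reactants: 30 C2 ketone
Product: 31 2α,4α-dihydroxy-4β-isopropyl-1β,8-dimethyl-6β-(3,4,5-trimethoxybenzoyloxy)-5β-H-hydroazul-8-ene
Conditions: NaBH4, CeCl3·7H2O, MeOH, −40 °C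
Reagents that add atoms: none
Why: Luche-type borohydride reduction, compatible with the aryl ester; hydride should attack the cyclopentanone on the β-face, because the α-face carries the seven-membered ring (C10) and the pseudo-axial C4 hydroxyl while the isopropyl group sits pseudo-equatorial, giving the 2α-alcohol (trans to the C1 methyl).

Step 21
Reactants: 31 2α-alcohol; 32 angelic acid
Product: 34 2α-angeloyloxy-4α-hydroxy-4β-isopropyl-1β,8-dimethyl-6β-(3,4,5-trimethoxybenzoyloxy)-5β-H-hydroazul-8-ene (CNP0112256.1), via angelic 2,4,6-trichlorobenzoic anhydride 33 (not isolated)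
Conditions: 32, 2,4,6-Cl3C6H2COCl, Et3N, toluene, rt; then 31, 75 °C
Reagents that add atoms: angelic acid (32), C/C=C(/C)C(=O)O
Why: Yamaguchi-type acylation with the pre-formed mixed anhydride and no nucleophilic catalyst should keep the Z geometry (no isomerisation to the tiglate); the tertiary C4 hydroxyl is not acylated.

**Compound list**

1 | (R)-(−)-Wieland–Miescher ketone | O=C1CCCC2=CC(=O)CC[C@@]12C | starting material
2 | ethylene glycol | OCCO | starting material
3 | 1β-methyl-Δ5(6)-octalin-2,8-dione bis(ethylene ketal) | O1CCOC12CCC=C3CC4(OCCO4)CC[C@@]23C | intermediate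
4 | 1β-methyl-Δ5(6)-octalin-2,4,8-trione 2,8-bis(ethylene ketal) | O1CCOC12CC(=O)C=C3CC4(OCCO4)CC[C@@]23C | intermediate
5 | 4β-hydroxy-Δ5(6)-octalin bis-ketal | O1CCOC12C[C@H](O)C=C3CC4(OCCO4)CC[C@@]23C | intermediate
6 | 4-methoxybenzyl chloride | COc1ccc(CCl)cc1 | starting material
7 | 4β-PMB ether of 5 | O1CCOC12C[C@H](OCc5ccc(OC)cc5)C=C3CC4(OCCO4)CC[C@@]23C | intermediate
8 | 5α,6α-diol (trans-decalin; 4β-OPMB; 2,8-bis-ketal) | O1CCOC12C[C@H](OCc5ccc(OC)cc5)[C@@H](O)[C@]3(O)CC4(OCCO4)CC[C@@]23C | intermediate
9 | methanesulfonyl chloride | CS(Cl)(=O)=O | starting material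
10 | 6α-ol 5α-mesylate (key-step precursor) | O1CCOC12C[C@H](OCc5ccc(OC)cc5)[C@@H](OS(C)(=O)=O)[C@]3(O)CC4(OCCO4)CC[C@@]23C | intermediate
11 | cis-fused hydroazulen-6-one (4β-OPMB; 2,8-bis-ketal) | O1CCOC12C[C@H](OCc5ccc(OC)cc5)[C@H]3C(=O)CC4(OCCO4)CC[C@@]23C | intermediate
12 | 8-(2-hydroxyethoxy)-Δ7-en-6-one (vinylogous ester; C2 ketal) | O1CCOC12C[C@H](OCc4ccc(OC)cc4)[C@H]3C(=O)C=C(OCCO)CC[C@@]23C | intermediate
13 | 6α-allylic alcohol with 8-(2-hydroxyethoxy) enol ether | O1CCOC12C[C@H](OCc4ccc(OC)cc4)[C@H]3[C@@H](O)C=C(OCCO)CC[C@@]23C | intermediate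
14 | tert-butyldimethylsilyl chloride | CC(C)(C)[Si](C)(C)Cl | starting material
15 | bis-TBS ether of 13 | O1CCOC12C[C@H](OCc4ccc(OC)cc4)[C@H]3[C@@H](O[Si](C)(C)C(C)(C)C)C=C(OCCO[Si](C)(C)C(C)(C)C)CC[C@@]23C | intermediate
16 | hydroazulen-8-one (6α-OTBS; 4β-OPMB; C2 ketal) | O1CCOC12C[C@H](OCc4ccc(OC)cc4)[C@H]3[C@@H](O[Si](C)(C)C(C)(C)C)CC(=O)CC[C@@]23C | intermediate
17 | N-phenylbis(trifluoromethanesulfonimide) | O=S(=O)(N(c1ccccc1)S(=O)(=O)C(F)(F)F)C(F)(F)F | starting material
18 | potassium C8=C9 enolate of 16 (formed in the flask) | [K+].O1CCOC12C[C@H](OCc4ccc(OC)cc4)[C@H]3[C@@H](O[Si](C)(C)C(C)(C)C)CC([O-])=CC[C@@]23C | intermediate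
19 | C8=C9 enol triflate | O1CCOC12C[C@H](OCc4ccc(OC)cc4)[C@H]3[C@@H](O[Si](C)(C)C(C)(C)C)CC(OS(=O)(=O)C(F)(F)F)=CC[C@@]23C | intermediate
20 | methylmagnesium bromide | C[Mg]Br | starting material
21 | 8-methyl-Δ8(9) hydroazulene (6α-OTBS; 4β-OPMB; C2 ketal) | O1CCOC12C[C@H](OCc4ccc(OC)cc4)[C@H]3[C@@H](O[Si](C)(C)C(C)(C)C)CC(C)=CC[C@@]23C | intermediate
22 | 4β-alcohol (6α-OTBS; C2 ketal) | O1CCOC12C[C@H](O)[C@H]3[C@@H](O[Si](C)(C)C(C)(C)C)CC(C)=CC[C@@]23C | intermediate
23 | C4 ketone (6α-OTBS; C2 ketal) | O1CCOC12CC(=O)[C@H]3[C@@H](O[Si](C)(C)C(C)(C)C)CC(C)=CC[C@@]23C | intermediate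
24 | isopropylmagnesium chloride | CC(C)[Mg]Cl | starting material
25 | isopropylcerium dichloride (formed in the flask) | CC(C)[Ce](Cl)Cl | intermediate
26 | 4α-hydroxy-4β-isopropyl carbinol (6α-OTBS; C2 ketal) | O1CCOC12C[C@](O)(C(C)C)[C@H]3[C@@H](O[Si](C)(C)C(C)(C)C)CC(C)=CC[C@@]23C | intermediate
27 | 4α,6α-diol (C2 ketal) | O1CCOC12C[C@](O)(C(C)C)[C@H]3[C@@H](O)CC(C)=CC[C@@]23C | intermediate
28 | 3,4,5-trimethoxybenzoic acid | COc1cc(C(=O)O)cc(OC)c1OC | starting material
29 | 6β-(3,4,5-trimethoxybenzoate) (C2 ketal) | O1CCOC12C[C@](O)(C(C)C)[C@H]3[C@H](OC(=O)c4cc(OC)c(OC)c(OC)c4)CC(C)=CC[C@@]23C | intermediate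
30 | C2 ketone | O=C1C[C@](O)(C(C)C)[C@H]2[C@H](OC(=O)c3cc(OC)c(OC)c(OC)c3)CC(C)=CC[C@@]12C | intermediate
31 | 2α-alcohol | O[C@H]1C[C@](O)(C(C)C)[C@H]2[C@H](OC(=O)c3cc(OC)c(OC)c(OC)c3)CC(C)=CC[C@@]12C | intermediate
32 | angelic acid [(Z)-2-methylbut-2-enoic acid] | C/C=C(/C)C(=O)O | starting material
33 | angelic 2,4,6-trichlorobenzoic anhydride (formed in the flask) | C/C=C(/C)C(=O)OC(=O)c1c(Cl)cc(Cl)cc1Cl | intermediate
34 | CNP0112256.1 | C/C=C(/C)C(=O)O[C@H]1C[C@](O)(C(C)C)[C@H]2[C@H](OC(=O)c3cc(OC)c(OC)c(OC)c3)CC(C)=CC[C@@]12C | target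

**Step count**

Total: 21 steps. Longest linear sequence: 21 steps (1 → 34); all other partners are commercial.

**Steps most likely to fail**

Step 7 (key step). The ketone already formed can be deprotonated by alkoxide that has not yet rearranged. The C7 enolate would then open the C8 ketal ahead of time, and the C5 enolate could expel 4-methoxybenzyl alcoholate, which would erase the C4 oxygen and the new C5 centre. The fallback leaves the alkoxide manifold: the shift is run as an aluminium-promoted rearrangement of the β-mesyloxy alcohol (Et3Al, CH2Cl2, −78 °C, Tsuchihashi–Suzuki type). The aluminium alkoxide migrates while the Lewis acid pulls off the sulfonate, and no free base or enolate is present. It sets out from 10 and returns at 11; no new compound is made (F0).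

Step 18. The oxyphosphonium ion of the crowded 6α-alcohol may lose H-5 (anti) by E2 elimination to a C5=C6 alkene faster than it is displaced. The step also gives the wrong epimer if facial control in step 9 has delivered 6β- instead of 6α-alcohol. The fallback sets C6 by thermodynamic control instead of SN2. From 27, Dess–Martin oxidation gives the C6 ketone F1. Dissolving-metal reduction (Li, NH3/THF, t-BuOH, −78 °C) should then give the more stable equatorial 6β-alcohol F2, with H-6 in the slot flanked by C1 and C4. Acylation with 3,4,5-trimethoxybenzoyl chloride (DMAP, pyridine) returns to the route at 29.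

Step 20. Facial selectivity may be poor: the β-isopropyl group, 1,3 to C2, could steer hydride to the α-face. The fallback corrects the centre by substitution. From 30 the reduction product is then the 2β-alcohol F3. Mitsunobu reaction with chloroacetic acid (PPh3, DIAD) inverts it to the 2α-chloroacetate F4, the nucleophile using the α-face that the hydride had used. Thiourea/NaHCO3 in ethanol removes the chloroacetyl group without touching the aryl ester and returns to the route at 31.

**Further compounds**

F0 | step 7 | none | none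
F1 | step 18 | C6 ketone (4α-hydroxy-4β-isopropyl; Δ8; C2 ketal) | O1CCOC12C[C@](O)(C(C)C)[C@H]3C(=O)CC(C)=CC[C@@]23C
F2 | step 18 | 6β-alcohol (4α,6β-diol; C2 ketal) | O1CCOC12C[C@](O)(C(C)C)[C@H]3[C@H](O)CC(C)=CC[C@@]23C
F3 | step 20 | 2β-alcohol (C2 epimer of 31) | O[C@@H]1C[C@](O)(C(C)C)[C@H]2[C@H](OC(=O)c3cc(OC)c(OC)c(OC)c3)CC(C)=CC[C@@]12C
F4 | step 20 | 2α-chloroacetate | ClCC(=O)O[C@H]1C[C@](O)(C(C)C)[C@H]2[C@H](OC(=O)c3cc(OC)c(OC)c(OC)c3)CC(C)=CC[C@@]12C
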